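The data were computed on assumed constants; scatter was added.

The trap here is to read elm's plateau as the yield of the recipe: at the same 0.90 equiv of partner, cedar still climbs from 82.0% at 8.00 h to 86.0% at 15.0 h.

| flask | substrate | partner | precatalyst | remark | time |
|---|---|---|---|---|---|
| cedar | 0.014 M (in portions, 2) | 0.90 equiv | 0.5 mol% | run made earlier; portions every 2.0 h |  |
| elm | 0.061 M (in portions, 2) | 0.90 equiv | 0.5 mol% | run made earlier; portions every 2.0 h |  |
| alder | 0.010 M (in portions, 2) | 0.94 equiv | 0.5 mol% | run made earlier; portions every 2.0 h |  |
| Thursday's | 0.010 M (in portions, 2) | 0.900 equiv | 0.5 mol% | the portions of substrate follow each other after 2.0 h, the first at the start | 20 h |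
| Tuesday's | 0.010 M (in portions, 2) | 0.900 equiv | 0.3 mol% | the portions of substrate follow each other after 2.0 h, the first at the start | 20 h |
| Sunday's | 0.040 M (in portions, 2) | 0.900 equiv | 0.5 mol% | the portions of substrate follow each other after 1.0 h, the first at the start | 20 h |
| Wednesday's | 0.040 M (in portions, 2) | 2.70 equiv | 0.5 mol% | the portions of substrate follow each other after 2.0 h, the first at the start | 20 h |
| Monday's | 0.010 M (in portions, 2) | 0.600 equiv | 0.5 mol% | the portions of substrate follow each other after 4.0 h, the first at the start | 20 h |

| run | time / h | target / % | substrate / % |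
|---|---|---|---|
| cedar | 1.00 | 10.3 | 38.2 |
| cedar | 2.00 | 26.2 | 23.2 |
| cedar | 4.00 | 66.5 | 31.2 |
| cedar | 8.00 | 82.0 | 16.3 |
| cedar | 15.0 | 86.0 | 11.0 |
| elm | 3.00 | 89.0 | 10.7 |
| elm | 6.00 | 89.1 | 11.0 |
| elm | 8.00 | 88.4 | 9.3 |
| elm | 12.0 | 90.1 | 10.5 |
| elm | 15.0 | 88.6 | 10.1 |
| alder | 3.00 | 36.8 | 62.1 |
| alder | 6.00 | 67.0 | 29.6 |
| alder | 8.00 | 75.3 | 22.2 |
| alder | 12.0 | 81.7 | 15.0 |
| alder | 15.0 | 85.6 | 11.9 |

(scatter of a reading: 0.5 percentage points)

- the flasks put in order of amount of target, in percent of the substrate charged, best first, at 20 h (Thursday's / Tuesday's / Sunday's / Wednesday's / Monday's)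
- the same order at 2.0 h (Thursday's / Tuesday's / Sunday's / Wednesday's / Monday's)
- the amount of target, in percent of the substrate charged of the flask you put first, at 20 h
- the amount of target, in percent of the substrate charged of the flask you put last, at 20 h

- on the list of suspects stand: partner + precatalyst -> catalyst + spent reagent; substrate + partner + catalyst -> catalyst + target; substrate + partner -> uncatalysed product

What is the ceiling? Elm stays near 90.1% of target with 10.5% of substrate left, as a partner charge of 0.90 equiv allows, so partner is the limiting reagent there. We take each flask's ceiling as the smaller of its two charges, less the loss shown by alder's balance at 15.0 h, 2.5 percentage points.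

Does a flask reach its ceiling in time? Between 8.00 h and 12.0 h, alder gains 6.4 points of target, with mean substrate 18.6% and mean partner 12.6%, both on the substrate charged. Replacing the catalyst curve by its mean over that window gives a coefficient of 0.683 h⁻¹.

Monday's has alder's concentration and a partner charge of 0.600 equiv, so partner is its smaller charge. Its substrate is no large excess and its catalyst changes too, so what follows is a rough reckoning by means, not a true first-order decay. Once both portions are in at 4.0 h, its substrate can end near 40.0% of the charge, and we take the midpoint between that and the whole charge, 70.0%, as its mean, which overstates the time before the second portion. The partner clock, the time in which the partner left falls by the factor e with substrate held at its mean, is then 2.09 h. With 9.57 clocks in 20 h, we commit Monday's to its ceiling, 57.5%.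

Near its end, Thursday's has a clock of 14.6 h, so it stays below its ceiling. The coefficient should go with the square of concentration, which gives Sunday's 0.915 h and puts it at its ceiling. Wednesday's has the higher ceiling because its substrate, not its partner, is the smaller charge. Tuesday's carries 0.3 mol% of precatalyst, less than Thursday's 0.5 mol%, so it comes after Thursday's.

The forecast gives Wednesday's > Sunday's > Thursday's > Tuesday's > Monday's at 20 h and Sunday's > Wednesday's > Thursday's > Tuesday's > Monday's at 2.0 h, with 99% on top and 56% at the bottom, below our figure for Monday's. Its ground: “Target plateaus near the partner charge”.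

The flasks give Wednesday's > Sunday's > Thursday's > Tuesday's > Monday's and Sunday's > Wednesday's > Thursday's > Tuesday's > Monday's, with 99.1% and 57.6%.

    partner + precatalyst → catalyst + spent reagent (k = 0.00200 M⁻¹ s⁻¹)
    substrate + partner + catalyst → catalyst + target (k = 1800 M⁻² s⁻¹)
    substrate + partner → uncatalysed product (k = 3.50 × 10⁻⁴ M⁻¹ s⁻¹)

Monday's keeps 0.530% of its partner at 20.0 h, against the clock's 0.00706%. Now take one more flask like Monday's, at 0.0025 M of substrate, a quarter of the concentration. Squaring stretches the clock to 33.5 h, so 20 h is 0.597 of a clock. That reckons 55.0% of the partner left and 27.0% of target. The flask holds 17.2% of its catalyst in the active form, 16.4% of target and 67.9% of its partner at 20.0 h.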